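(All runs were generated by integration from invented constants, and the scatter is random.)

At its start the cedar run gains target at 0.0394 d⁻¹ as a share of the solid substrate charged, and late in the cedar run it gains 0.0204 d⁻¹, about half of the early rate, even though its second portion of reagent went in after 3.0 d.

| flask | solid substrate | reagent | temperature | remark | time |
|---|---|---|---|---|---|
| larch | 0.098 M | 0.046 M (in portions, 2) | −10 °C | run made earlier; portions every 3.0 d |  |
| cedar | 0.098 M | 0.10 M (in portions, 2) | 15 °C | run made earlier; portions every 3.0 d |  |
| ash | 0.049 M | 0.0686 M (in portions, 2) | −10 °C | run made earlier; portions every 3.0 d |  |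
| summer | 0.098 M | 0.0686 M | −5 °C | everything together at the start | 6.0 d |
| spring | 0.098 M | 0.0686 M (in portions, 2) | 35 °C | the portions of reagent follow each other after 3.0 d, the first at the start | 6.0 d |

| larch: time / d | larch: target / % | cedar: time / d | cedar: target / % | ash: time / d | ash: target / % |
|---|---|---|---|---|---|
| 12.0 | 2.9 | 1.04 | 4.1 | 12.0 | 4.0 |
| 25.0 | 5.2 | 2.50 | 8.6 | 25.0 | 10.1 |
| 40.0 | 6.5 | 6.00 | 23.3 | 40.0 | 13.8 |
| 50.0 | 9.0 | 15.0 | 41.7 | 50.0 | 18.7 |

(each reading ± 1 percentage point)

- which one finishes higher in amount of target, in percent of the solid substrate charged ("neither" within 2 percentage points) (summer / spring / neither)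
- amount of target at the end, in percent of the solid substrate charged, summer
- amount of target at the end, in percent of the solid substrate charged, spring

- at the start none of the solid substrate is in solution
- what has only dissolved of solid substrate counts as not reacted
- a reading or a percentage of target counts all its forms, free or not

So the starting rate does not carry through to the end of cedar, and I need a ceiling as well. I take one reagent per target and carry the bound share, the part of the charged reagent that sits in target late in a run: cedar's last reading gives 40.9%, with the scatter of the readings, and cedar is still climbing there. On spring's charge this share means an estimated ceiling of 28.6% of the solid substrate.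

The rates say which flask meets that ceiling. The larch run averages 0.00180 d⁻¹, so per unit of reagent, cedar's first portion runs faster by a factor of 20.1. Spreading that factor evenly over the degrees, I reckon that summer gains 0.00489 d⁻¹, which is 2.94% over its time. That stays below the ceiling, which holds for summer's equal charge too, so I let summer keep its straight line, the pseudo-zero-order case. I put spring's start at 0.299 d⁻¹, and at that rate my estimate passes the ceiling before its second portion. My own reckoning is therefore 2.94% for summer and 28.6% for spring.

The forecast also says spring, with 3.6% (2.3% to 5.5%) for summer and 35% (24% to 52%) for spring, and it adds: “The stoichiometry is the main uncertainty”. For spring my figure is lower than the forecast's.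

The flask gives 3.09% for summer and 21.9% for spring, so spring finishes higher. At the end of spring, side product holds 72.4% of the solid substrate charged. Spring's bound share at its end comes to 31.3%, lower than the 40.9% read from cedar.

    solid substrate ⇌ dissolved substrate, rate k1*(cs1 - [dissolved substrate]) while solid is left; crystals form when [dissolved substrate] > cs1 (solubility = 0.0630 M, k = 0.360 h⁻¹)
    dissolved substrate + reagent ⇌ target (K = 110 L mol⁻¹, k = 0.300 L mol⁻¹ h⁻¹, Ea = 70.0 kJ mol⁻¹, ΔH = −24.0 kJ mol⁻¹)
    2 dissolved substrate → side product (k = 0.350 L mol⁻¹ h⁻¹, Ea = 88.0 kJ mol⁻¹)
    solid product ⇌ target, rate k4*(cs4 - [target]) while solid is left; crystals form when [target] > cs4 (solubility = 40.0 mM, k = 1.20 h⁻¹)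
    (constants at 35 °C)

For the neighbour of spring with 0.12 M of reagent, spring's bound share gives 38.3%. The simulation gives 33.6%, so the share there is lower still, at 27.4%.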